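Slowness is the complaint about this flask, so the next run must choose what to change: partner, protic impurity or initiator.

    partner + protic impurity → quenched reagent (k1 = 0.50 L mol⁻¹ s⁻¹)
    substrate + initiating radical → chain carrier (k2 = 17000 L mol⁻¹ s⁻¹)
    initiator → 2 initiating radical (k3 = 1.4 × 10⁻⁴ s⁻¹)
    partner + chain carrier → product + initiating radical (k4 = 44000 L mol⁻¹ s⁻¹)
    2 initiating radical → ended chains (k5 = 6.4 × 10⁶ L mol⁻¹ s⁻¹)

substrate 33 mM; partner 132 mM (in portions, 4); protic impurity 3.30 mM; initiator 1.7 mM; time 15 min; the portions of partner follow each other after 40 s, the first at the start

- two of one species on the left: rate k times its square, two consumed each time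
- run time (flask): 15 min

* how much of the substrate has reacted by 15 min
* how much product there is at 15 min, in percent of the substrate charged

Here is our own reckoning. The chain steps hand the initiating radical back, so in this flask its steady-state level is where the initiator's making of it balances its ending in pairs:

radical level = square root of (1.4 × 10⁻⁴ s⁻¹ × 1.7 mM / 6.4 × 10⁶ L mol⁻¹ s⁻¹) = 1.93 × 10⁻⁴ mM

Substrate then falls pseudo-first-order at 0.00328 s⁻¹. The chain carrier goes at 1450 s⁻¹ on the first portion of partner alone, far faster, so we count each substrate lost as product formed. Protic impurity takes 3.30 mM of partner, less than one portion of 33.0 mM, and substrate, the limiting reagent, needs a quarter of the partner charge.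

The initiator sags with a half-life of 83 min, and the radical level follows its square root, so the 900 s of the run count as an effective 872 s. What we carry forward is the e-folding count, the number of times substrate falls by a factor e during the run:

e-folding count = 0.00328 s⁻¹ × 872 s = 2.86

substrate left = exp(−count) = 5.73%

We commit to 94.3% for both answers. The next run keeps partner and protic impurity as they are; if more conversion is wanted it raises the initiator, and our count goes with the square root of that charge.

The forecast gives 94.3% and 94.3%, holding that “the carrier is converted promptly and essentially every substrate consumed ends up as product”.

The simulation gives 94.3% and 94.3%. The forecast would be off by 5 points if this flask were charged with 1.04 mM of initiator, all else held, and there our count is 2.23 and leaves 10.8% of the substrate. For the neighbour flask with 6.8 mM of initiator, the count is 5.72, twice as large, which leaves 0.328%. The simulated neighbour flask ends with 0.33% of its substrate and a conversion of 99.7%.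

The numbers are invented; the flask was simulated.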